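## Numbering and remarks

- Atom numbering (terpenoid convention): ring A is C1–C5 and C10 (gem-dimethyl at C4); ring B is C5–C10 (angular methyl at C10, hydroxyl and methyl at C8, chain at C9). C11 is the chain carbon on C9, C12 the next one. β is the face of ring B that carries the C10 methyl, α the opposite face.
- Assumption: the (R)-configured binaphthol ligand is written in step 3 as the one that leads to the (5R,10S) series; if the sense of induction is the opposite, its enantiomer is used.
- Remark: the key-step product 6 is drawn with the ester equatorial on ring B, which in the cis-fused series means trans to the C10 methyl; this centre is epimerisable and is erased in step 4.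

## Analysis of the target

The target 18 (C30H52O) is a bicyclic triterpenoid alcohol: a decalin of ring A and ring B that carries at C9 a (3E,7E)-4,8,12-trimethyltrideca-3,7,11-trienyl chain with three trisubstituted alkenes. It has four contiguous stereocentres, C5 (R), C10 (S), C9 (R) and C8 (R): H5 and the C10 methyl are cis (cis-fused decalin), the C9 chain is cis to the C10 methyl, and at C8 the methyl is cis and the hydroxyl trans to the chain. A cis-decalin of this pattern should strongly prefer the chair–chair form with C4 equatorial and C1 axial on ring B, because the other form holds the quaternary C4 axial over ring B; in the preferred form the C9 chain and the C8 hydroxyl are trans-diaxial and the α face of ring B is screened by the C1 methylene. The C9 configuration is therefore the less stable one and also the one with hydrogen on the screened face, so neither equilibration next to a carbonyl group nor simple reagent approach will give it. C8, by contrast, can be set by attack of a methyl nucleophile on a C8 ketone from the open β face. The sensitive groups are the tertiary alcohol (ionisation, dehydration) and the chain alkenes (acid-induced cyclisation or isomerisation), so the chain must arrive after all acid chemistry, with its E geometry bought in. The hard part is the enantioselective construction of a cis ring fusion with the quaternary C10 next to the quaternary C4. The strategy rests on one feature: the cis relation of H5 and the C10 methyl across C5–C10 is the image of a Z trisubstituted alkene C5=C10 in an open chain that is closed by antiperiplanar addition.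

## Retrosynthetic reasoning

**C11–C12.** The last bond cut joins the decalin to the chain. Cutting here lets all three alkenes come from 15 with fixed geometry and keeps them away from every acidic step. The carbanion is placed on C11 (sulfone 14) and the leaving group on the allylic C12 (15). The reverse pairing would need substitution at the doubly β-branched C11, and a sulfone on the chain would be allylic and could scramble the C13 alkene on removal. So 18 comes from 17 by reductive desulfonylation, and 17 from 14 and 15 by alkylation.

**C9–H.** The C9 centre of 14 is traced back to vinyl sulfone 13, in which C9 is trigonal. The forward reaction must put hydrogen on the α face of C9, against both steric approach and thermodynamic preference. The α-hydroxyl at C8 is the only handle on that face, so a hydroxyl-directed hydrogenation is required; it fixes C9 relative to C8 by mechanism.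

**C11–S and C9=C11.** 13 goes back to the tertiary allylic alcohol 10 with an exocyclic methylene. The forward reaction adds a sulfonyl radical to the terminal carbon and then eliminates a selenoxide. Because C8 and C10 carry no hydrogen, only the C9=C11 alkene can form.

**C8–CH3.** 10 goes back to enone 9 by removing the C8 methyl. The cut is made at this stage because C9 is trigonal: no neighbouring centre can bias or be disturbed, so face selection at C8 depends only on the ring fusion.

**Oxidation level at C11 (no skeletal bond cut).** 9 goes back through enol ether 7 to keto ester 6. The ester carbon of 6 is C11; lowering its oxidation level while C9 is made trigonal removes the epimerisable C9 centre of 6, which otherwise would have to be controlled.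

**C4–C5 and C9–C10.** Both ring bonds of 6 are cut together, opening rings A and B to the dienyl β-keto ester 5. This is the only disconnection that derives the cis fusion from an alkene geometry and at the same time leaves oxygen at C8 and a carbon at C9. The forward reaction must be a concerted, enantioselective, proton-initiated bicyclisation.

**C6–C7.** 5 is cut between the allylic carbon of the neryl unit and the terminal carbon of the acetoacetate, giving bromide 2 and keto ester 3; 2 comes from nerol 1. The Z alkene is bought, not made.

## Alternatives that were turned down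

**Alternative 1:** The disconnection is C1–C10: ring B is the cyclohexene bridge of the bicyclic vinyl carbinol A1, and ring A is closed by a [3,3] shift. In the forward direction the potassium alkoxide of A1 would undergo an anionic oxy-Cope rearrangement (C3–C8 broken, C1–C10 formed) to ketone A2, with a C3 carbonyl and a C8=C9 alkene.
- For it: the cage lets C1 reach C10 only from the side of the C3–C4 bridge, so the cis fusion is a geometric necessity. On this point it is stronger than a cation–olefin cascade, where a stepwise path can leak to the trans series. The C8=C9 alkene of A2 with hydrogen on C9 would also let C11 be brought to C9 from the open β face, a more direct answer to the C9 problem than the erase-and-reset sequence used here.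
- Against it: A2 has neither C11 nor the C8 oxygen and carries a C3 carbonyl that must be deleted. A1 needs a Diels–Alder construction of the cage, a gem-dimethylation, a facially selective vinyl addition and an asymmetric cycloaddition or a resolution, roughly seven or eight steps before the key step.
- Comparison: the chosen route reaches the bicycle with C8 oxygenated and C11 in place three steps from nerol; it gives up the structural guarantee of the fusion.

**Alternative 2:** The disconnection is C8–C9, with ring B closed last on the ring A keto acrylate A3. A samarium-based one-electron reductant would turn the C8 methyl ketone into a ketyl that adds 6-exo to C9 of the acrylate, giving hydroxy ester A4.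
- For it: C8 and C9 are set in the ring-forming step, and ketyl–olefin additions normally place the hydroxyl and the new acetate arm trans, which is the relation of the target. On the C8/C9 problem it is stronger than the chosen route, which spends steps 6 to 8 on it.
- Against it: the difficulty moves into A3, whose vicinal C5 stereocentre and quaternary C10 next to the gem-dimethyl carbon are as hard to make in one enantiomer as the ring fusion itself. The facial relation of C9 to C10 is not fixed by the mechanism. The ester handle ends at C12, so the chain would need a new C12–C13 bond and a newly made E-trisubstituted alkene instead of a bought farnesyl unit.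
- Comparison: the chosen route is shorter to the bicycle and attaches the chain in one alkylation.

**Alternative 3:** The disconnection is C5–C6 and C10–CH3 on cyclohexenone A5, with ring B closed later at C8–C9. A copper catalyst with a chiral diphosphine would add Grignard reagent A6 to C5 of A5, and the enolate would be methylated at C10 trans to the new chain, giving A7.
- For it: the enantioselective step is an established catalytic reaction type, which is stronger than the chiral acid step used here, whose substrate type has not been shown. The trans alkylation translates reliably into the cis relation of H5 and the C10 methyl.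
- Against it: C5 of A5 is flanked by the quaternary C4 and the enone is α-substituted, the least favourable case for conjugate addition. A7 carries a C1 carbonyl to be removed. Ring B closure by ester enolate addition to the C8 ketone is reversible, so C8 and C9 would fall under thermodynamic control, which does not favour the target arrangement.
- Comparison: the chosen route offers brevity, no superfluous oxygen, and a resolution fallback for its one uncertain step.

Key step: step 3

## Route

Step 1
Reactants: 1 nerol
Product: 2 (2Z)-1-bromo-3,7-dimethylocta-2,6-diene (neryl bromide)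
Conditions: PBr3 (0.4 equiv), pyridine (cat.), Et2O, −10 °C
Reagents that add atoms: phosphorus tribromide, BrP(Br)Br
Why: Substitution of the primary allylic alcohol through its phosphite ester (SN2); the low temperature should prevent allylic transposition and Z/E scrambling, so the Z geometry that encodes the cis fusion is kept.

Step 2
Reactants: 3 methyl acetoacetate; 2 neryl bromide
Product: 5 methyl (6Z)-7,11-dimethyl-3-oxododeca-6,10-dienoate, via acetoacetate dianion 4 (not isolated)
Conditions: NaH, THF, 0 °C; n-BuLi, 0 °C; then 2, 0 °C → rt; then 1 M HCl
Reagents that add atoms: none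
Why: γ-Alkylation of the acetoacetate dianion: the more basic terminal carbanion reacts selectively with the primary allylic bromide by SN2, which should leave the Z alkene untouched.

Step 3
Reactants: 5 methyl (6Z)-7,11-dimethyl-3-oxododeca-6,10-dienoate
Product: 6 methyl (1S,4aR,8aS)-5,5,8a-trimethyl-2-oxodecahydronaphthalene-1-carboxylate
Conditions: (R)-2'-(2-fluorobenzyloxy)-1,1'-binaphthalen-2-ol (2.2 equiv), SnCl4 (2.0 equiv), toluene, −78 → −40 °C; then aq. NaHCO3
Reagents that add atoms: none
Why: Proposed new method: the SnCl4-bound binaphthol is a strong chiral Brønsted acid that should protonate C3 of the terminal alkene while C5 of the Z alkene attacks the developing C4 cation and the enol carbon C9 captures C10; the closest known reaction types are the binaphthol·SnCl4-induced enantioselective cyclisation of polyprenoids that end in arene, phenol or hydroxyl groups and the SnCl4-promoted racemic bicyclisation of dienyl β-keto esters. Ring A closes 6-endo at the C5=C10 alkene (bond C4–C5) and ring B closes 6-endo at the enol C8=C9 (bond C9–C10), both through chair-like arrangements. C5 and C10 are set together: antiperiplanar addition across the Z alkene puts H5 and the C10 methyl on the same side, and the chiral acid selects which face of C5=C10 bonds to C4, which fixes the absolute sense. C9 is set by the chelated Z enol, whose ester lies trans to C7 and should therefore end equatorial on ring B, trans to the C10 methyl; this centre is epimerisable through the enol and is erased in step 4. The step needs (a) concerted closure, helped by the short tether and the nucleophilic enol so that no free C10 cation loses the alkene geometry, and (b) face selection, which requires the chiral acid to outrun achiral proton sources formed when the keto ester binds SnCl4, hence the low temperature and the excess of ligand over SnCl4.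

Step 4
Reactants: 6 methyl (1S,4aR,8aS)-5,5,8a-trimethyl-2-oxodecahydronaphthalene-1-carboxylate
Product: 7 methyl (4aR,8aS)-2-methoxy-5,5,8a-trimethyl-3,4,4a,5,6,7,8,8a-octahydronaphthalene-1-carboxylate
Conditions: HC(OMe)3, p-TsOH·H2O (cat.), MeOH, 50 °C
Reagents that add atoms: trimethyl orthoformate, COC(OC)OC
Why: Acid-catalysed enol ether formation of a cyclic β-keto ester gives the conjugated β-methoxy enoate; C9 becomes trigonal so any epimer or enol content of 6 converges, and C5 and C10 are not enolisable.

Step 5
Reactants: 7 methyl (4aR,8aS)-2-methoxy-5,5,8a-trimethyl-3,4,4a,5,6,7,8,8a-octahydronaphthalene-1-carboxylate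
Product: 9 (4aR,8aS)-5,5,8a-trimethyl-1-methylideneoctahydronaphthalen-2(1H)-one, via allylic alcohol 8 (not isolated)
Conditions: i-Bu2AlH (2.5 equiv), CH2Cl2, −78 → −20 °C; then 1 M HCl, THF, 0 °C
Reagents that add atoms: water, O
Why: 1,2-Reduction of the vinylogous carbonate gives the 3-alkoxy allylic alcohol, which ionises under mild acid with help from the enol ether oxygen; hydrolysis of the oxocarbenium ion releases methanol and leaves the α-methylene ketone (Stork–Danheiser-type 1,3-transposition), keeping the ester carbon as C11.

Step 6
Reactants: 9 (4aR,8aS)-5,5,8a-trimethyl-1-methylideneoctahydronaphthalen-2(1H)-one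
Product: 10 (2R,4aR,8aS)-2,5,5,8a-tetramethyl-1-methylidenedecahydronaphthalen-2-ol
Conditions: MeLi, CeCl3, THF, −78 °C; then H2O
Reagents that add atoms: methyllithium, [Li]C
Why: Organocerium 1,2-addition to the enone suppresses enolisation at C7 and conjugate addition; in the preferred conformer the α face of C8 is blocked by the syn-axial C1 methylene, so the methyl should enter equatorially from the β face, giving the 8β-methyl and the axial 8α-hydroxyl (8R).

Step 7
Reactants: 10 (2R,4aR,8aS)-2,5,5,8a-tetramethyl-1-methylidenedecahydronaphthalen-2-ol
Product: 13 (2R,4aR,8aS)-2,5,5,8a-tetramethyl-1-[(phenylsulfonyl)methylidene]decahydronaphthalen-2-ol, via selenide adduct 11 (not isolated), via selenoxide 12 (not isolated)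
Conditions: PhSO2SePh (1.2 equiv), AIBN (cat.), C6H6, 80 °C; then 30% H2O2, pyridine, CH2Cl2, 0 °C → rt
Reagents that add atoms: Se-phenyl benzenesulfonoselenoate, O=S(=O)([Se]c1ccccc1)c1ccccc1
Why: Radical-chain selenosulfonation places the sulfonyl group on the terminal C11 and the selanyl group on C9; selenoxide syn-elimination can only use a C11 hydrogen because C8 and C10 bear none, so the vinyl sulfone is the single regiochemical outcome, the neutral conditions spare the tertiary allylic alcohol, and either alkene geometry serves step 8.

Step 8
Reactants: 13 (2R,4aR,8aS)-2,5,5,8a-tetramethyl-1-[(phenylsulfonyl)methylidene]decahydronaphthalen-2-ol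
Product: 14 (1R,2R,4aR,8aS)-2,5,5,8a-tetramethyl-1-[(phenylsulfonyl)methyl]decahydronaphthalen-2-ol
Conditions: H2 (1 atm), [Ir(cod)(PCy3)(py)]PF6 (10 mol%), CH2Cl2, rt
Reagents that add atoms: none
Why: Hydroxyl-directed homogeneous hydrogenation: the axial 8α-hydroxyl binds the cationic iridium and both hydrogens should be delivered to the α face of C9=C11, so H9 ends cis to the hydroxyl and C11 ends β and axial (9R), the arrangement that neither equilibration nor approach from the open β face would give.

Step 9
Reactants: 14 (1R,2R,4aR,8aS)-2,5,5,8a-tetramethyl-1-[(phenylsulfonyl)methyl]decahydronaphthalen-2-ol; 15 (2E,6E)-farnesyl bromide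
Product: 17 (1R,2R,4aR,8aS)-2,5,5,8a-tetramethyl-1-[(3E,7E)-4,8,12-trimethyl-1-(phenylsulfonyl)trideca-3,7,11-trien-1-yl]decahydronaphthalen-2-ol, via sulfone dianion 16 (not isolated)
Conditions: n-BuLi (2.1 equiv), THF–DMPU, −78 °C; then 15, −78 → −20 °C; then H2O
Reagents that add atoms: none
Why: Alkylation of the α-sulfonyl carbanion (as the oxido sulfone dianion) with the primary allylic bromide by SN2 forms C11–C12 without touching the E alkenes; the new C11 centre is of no consequence because it is removed in step 10.

Step 10
Reactants: 17 (1R,2R,4aR,8aS)-2,5,5,8a-tetramethyl-1-[(3E,7E)-4,8,12-trimethyl-1-(phenylsulfonyl)trideca-3,7,11-trien-1-yl]decahydronaphthalen-2-ol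
Product: 18 (1R,2R,4aR,8aS)-2,5,5,8a-tetramethyl-1-[(3E,7E)-4,8,12-trimethyltrideca-3,7,11-trien-1-yl]decahydronaphthalen-2-ol
Conditions: Na(Hg) (6%), Na2HPO4, MeOH–THF, −20 → 0 °C
Reagents that add atoms: none
Why: Reductive desulfonylation by electron transfer; the sulfone is homoallylic, not allylic, so no alkene transposition is possible, the free tertiary alcohol is tolerated and no ring stereocentre is touched.

## Compound list

1 | nerol, (2Z)-3,7-dimethylocta-2,6-dien-1-ol | CC(C)=CCC/C(C)=C\CO | starting material
2 | (2Z)-1-bromo-3,7-dimethylocta-2,6-diene (neryl bromide) | CC(C)=CCC/C(C)=C\CBr | intermediate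
3 | methyl acetoacetate (methyl 3-oxobutanoate) | COC(=O)CC(C)=O | starting material
4 | sodium lithium dianion of methyl acetoacetate (not isolated) | C=C([O-])C=C([O-])OC.[Na+].[Li+] | intermediate
5 | methyl (6Z)-7,11-dimethyl-3-oxododeca-6,10-dienoate | COC(=O)CC(=O)CC/C=C(/C)CCC=C(C)C | intermediate
6 | methyl (1S,4aR,8aS)-5,5,8a-trimethyl-2-oxodecahydronaphthalene-1-carboxylate (cis-fused; ester trans to the angular methyl) | COC(=O)[C@H]1[C@@]2(C)CCCC(C)(C)[C@H]2CCC1=O | intermediate
7 | methyl (4aR,8aS)-2-methoxy-5,5,8a-trimethyl-3,4,4a,5,6,7,8,8a-octahydronaphthalene-1-carboxylate | COC(=O)C=1[C@@]2(C)CCCC(C)(C)[C@H]2CCC=1OC | intermediate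
8 | [(4aR,8aS)-2-methoxy-5,5,8a-trimethyl-3,4,4a,5,6,7,8,8a-octahydronaphthalen-1-yl]methanol (not isolated) | OCC=1[C@@]2(C)CCCC(C)(C)[C@H]2CCC=1OC | intermediate
9 | (4aR,8aS)-5,5,8a-trimethyl-1-methylideneoctahydronaphthalen-2(1H)-one | C=C1[C@@]2(C)CCCC(C)(C)[C@H]2CCC1=O | intermediate
10 | (2R,4aR,8aS)-2,5,5,8a-tetramethyl-1-methylidenedecahydronaphthalen-2-ol | C=C1[C@@]2(C)CCCC(C)(C)[C@H]2CC[C@@]1(C)O | intermediate
11 | (2R,4aR,8aS)-2,5,5,8a-tetramethyl-1-(phenylselanyl)-1-[(phenylsulfonyl)methyl]decahydronaphthalen-2-ol (either configuration at C1; not isolated) | O=S(=O)(c1ccccc1)CC3([Se]c4ccccc4)[C@@]2(C)CCCC(C)(C)[C@H]2CC[C@@]3(C)O | intermediate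
12 | Se-oxide of 11 (either configuration at C1 and Se; not isolated) | O=S(=O)(c1ccccc1)CC3([Se](=O)c4ccccc4)[C@@]2(C)CCCC(C)(C)[C@H]2CC[C@@]3(C)O | intermediate
13 | (2R,4aR,8aS)-2,5,5,8a-tetramethyl-1-[(phenylsulfonyl)methylidene]decahydronaphthalen-2-ol (C=C geometry not defined; both isomers converge) | O=S(=O)(c1ccccc1)C=C3[C@@]2(C)CCCC(C)(C)[C@H]2CC[C@@]3(C)O | intermediate
14 | (1R,2R,4aR,8aS)-2,5,5,8a-tetramethyl-1-[(phenylsulfonyl)methyl]decahydronaphthalen-2-ol | O=S(=O)(c1ccccc1)C[C@@H]3[C@@]2(C)CCCC(C)(C)[C@H]2CC[C@@]3(C)O | intermediate
15 | (2E,6E)-farnesyl bromide, (2E,6E)-1-bromo-3,7,11-trimethyldodeca-2,6,10-triene | CC(C)=CCC/C(C)=C/CC/C(C)=C/CBr | starting material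
16 | dilithium salt of 14 (alkoxide and α-sulfonyl carbanion; not isolated) | O=S(=O)(c1ccccc1)[CH-][C@@H]3[C@@]2(C)CCCC(C)(C)[C@H]2CC[C@@]3(C)[O-].[Li+].[Li+] | intermediate
17 | (1R,2R,4aR,8aS)-2,5,5,8a-tetramethyl-1-[(3E,7E)-4,8,12-trimethyl-1-(phenylsulfonyl)trideca-3,7,11-trien-1-yl]decahydronaphthalen-2-ol (both epimers at the sulfonyl-bearing carbon) | CC(C)=CCC/C(C)=C/CC/C(C)=C/CC(S(=O)(=O)c1ccccc1)[C@@H]3[C@@]2(C)CCCC(C)(C)[C@H]2CC[C@@]3(C)O | intermediate
18 | (1R,2R,4aR,8aS)-2,5,5,8a-tetramethyl-1-[(3E,7E)-4,8,12-trimethyltrideca-3,7,11-trien-1-yl]decahydronaphthalen-2-ol | CC(C)=CCC/C(C)=C/CC/C(C)=C/CC[C@@H]1[C@@]2(C)CCCC(C)(C)[C@H]2CC[C@@]1(C)O | target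

## Step count and least certain steps

Total: 10 steps. Longest linear sequence: 10 steps (1 to 18); 15 enters in step 9.

**Step 3 (Proposed new method).** What may go wrong:
- racemic background protonation, because the keto ester competes with the binaphthol for SnCl4 and sets free achiral acid (low enantiomeric purity);
- an incomplete cascade that stops at monocyclic alkenes;
- stepwise closure through a free C10 cation, which loses the alkene geometry and lets trans-fused material form.

Fallback by known chemistry, from 5 back to 6: the cyclisation is run with SnCl4 alone in CH2Cl2 at 0 °C, the established racemic bicyclisation of dienyl β-keto esters. This gives 6 together with its mirror image, methyl (1R,4aS,8aR)-5,5,8a-trimethyl-2-oxodecahydronaphthalene-1-carboxylate F1. The mixture is condensed with (S)-1-phenylethylamine (cat. AcOH, toluene, azeotropic removal of water) to the diastereomeric enamino esters: methyl (4aR,8aS)-5,5,8a-trimethyl-2-{[(1S)-1-phenylethyl]amino}-3,4,4a,5,6,7,8,8a-octahydronaphthalene-1-carboxylate F2 from 6, and methyl (4aS,8aR)-5,5,8a-trimethyl-2-{[(1S)-1-phenylethyl]amino}-3,4,4a,5,6,7,8,8a-octahydronaphthalene-1-carboxylate F3 from F1. These are separated by crystallisation or chromatography, and F2 is hydrolysed (1 M HCl, THF) to 6.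

**Step 8.** What may go wrong: slow or poorly directed hydrogen delivery, because the α face of C9=C11 is flanked by the axial C1 methylene, so that undirected addition from the β face competes and the wrong C9 configuration forms; ionisation of the tertiary allylic alcohol by the cationic metal is a second risk.

Fallback, from 13 back to 14, replacing catalytic hydrogen delivery by an intramolecular hydride conjugate addition: 13 is deprotonated with n-BuLi (1 equiv, THF, −40 °C) and treated with LiAlH4. The alkoxyaluminium hydride bound to the 8α-oxygen should deliver hydride to C9, the β-carbon of the vinyl sulfone, on the α face, and protonation of the resulting α-sulfonyl carbanion gives 14. This fallback makes no compound outside the list (F0).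

**Step 7.** What may go wrong: an inefficient radical chain, because the tertiary C9 radical between two quaternary carbons transfers the selanyl group slowly and the sulfonyl radical adds reversibly; the alcohol may also rearrange under the oxidative work-up.

Fallback, from 9 back to 13, by ionic chemistry:
- Conjugate addition of benzenesulfinate (PhSO2Na, AcOH, EtOH) to 9 gives (1S,4aR,8aS)-5,5,8a-trimethyl-1-[(phenylsulfonyl)methyl]octahydronaphthalen-2(1H)-one F4. Its C9 configuration is the expected equatorial one and is erased later.
- MeLi and CeCl3 add from the β face to give (1S,2R,4aR,8aS)-2,5,5,8a-tetramethyl-1-[(phenylsulfonyl)methyl]decahydronaphthalen-2-ol F5, the C9 epimer of 14.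
- n-BuLi (2 equiv) and then PhSeCl give (1S,2R,4aR,8aS)-2,5,5,8a-tetramethyl-1-[(phenylselanyl)(phenylsulfonyl)methyl]decahydronaphthalen-2-ol F6.
- H2O2 oxidises F6 to its Se-oxide F7, whose syn-elimination can only use the C9 hydrogen and gives 13.

**Step 9.** What may go wrong: sluggish alkylation, because the C11 carbanion sits between two quaternary centres and is aggregated with the neighbouring alkoxide, leaving time for decomposition of the allylic bromide.

Fallback, from 14 back to 17, with the hydroxyl masked so that a monoanion is used: 14 is silylated (TMSOTf, 2,6-lutidine, CH2Cl2) to trimethyl{[(1R,2R,4aR,8aS)-2,5,5,8a-tetramethyl-1-[(phenylsulfonyl)methyl]decahydronaphthalen-2-yl]oxy}silane F8. Its lithio derivative (n-BuLi, 1.05 equiv, THF–DMPU) is alkylated with 15 to the trimethylsilyl ether of 17, F9, and dilute acid on work-up cleaves the silyl ether to 17.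

## Further compounds

F1 | step 3 | methyl (1R,4aS,8aR)-5,5,8a-trimethyl-2-oxodecahydronaphthalene-1-carboxylate | COC(=O)[C@@H]1[C@]2(C)CCCC(C)(C)[C@@H]2CCC1=O
F2 | step 3 | methyl (4aR,8aS)-5,5,8a-trimethyl-2-{[(1S)-1-phenylethyl]amino}-3,4,4a,5,6,7,8,8a-octahydronaphthalene-1-carboxylate | COC(=O)C=1[C@@]2(C)CCCC(C)(C)[C@H]2CCC=1N[C@@H](C)c1ccccc1
F3 | step 3 | methyl (4aS,8aR)-5,5,8a-trimethyl-2-{[(1S)-1-phenylethyl]amino}-3,4,4a,5,6,7,8,8a-octahydronaphthalene-1-carboxylate | COC(=O)C=1[C@]2(C)CCCC(C)(C)[C@@H]2CCC=1N[C@@H](C)c1ccccc1
F0 | step 8 | none | none
F4 | step 7 | (1S,4aR,8aS)-5,5,8a-trimethyl-1-[(phenylsulfonyl)methyl]octahydronaphthalen-2(1H)-one | O=S(=O)(c1ccccc1)C[C@H]3[C@@]2(C)CCCC(C)(C)[C@H]2CCC3=O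
F5 | step 7 | (1S,2R,4aR,8aS)-2,5,5,8a-tetramethyl-1-[(phenylsulfonyl)methyl]decahydronaphthalen-2-ol | O=S(=O)(c1ccccc1)C[C@H]3[C@@]2(C)CCCC(C)(C)[C@H]2CC[C@@]3(C)O
F6 | step 7 | (1S,2R,4aR,8aS)-2,5,5,8a-tetramethyl-1-[(phenylselanyl)(phenylsulfonyl)methyl]decahydronaphthalen-2-ol (both epimers at the selanyl-bearing carbon) | O=S(=O)(c1ccccc1)C([Se]c1ccccc1)[C@H]3[C@@]2(C)CCCC(C)(C)[C@H]2CC[C@@]3(C)O
F7 | step 7 | Se-oxide of F6 | O=S(=O)(c1ccccc1)C([Se](=O)c1ccccc1)[C@H]3[C@@]2(C)CCCC(C)(C)[C@H]2CC[C@@]3(C)O
F8 | step 9 | trimethyl{[(1R,2R,4aR,8aS)-2,5,5,8a-tetramethyl-1-[(phenylsulfonyl)methyl]decahydronaphthalen-2-yl]oxy}silane | O=S(=O)(c1ccccc1)C[C@@H]3[C@@]2(C)CCCC(C)(C)[C@H]2CC[C@@]3(C)O[Si](C)(C)C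
F9 | step 9 | trimethylsilyl ether of 17 (both epimers at the sulfonyl-bearing carbon) | CC(C)=CCC/C(C)=C/CC/C(C)=C/CC(S(=O)(=O)c1ccccc1)[C@@H]3[C@@]2(C)CCCC(C)(C)[C@H]2CC[C@@]3(C)O[Si](C)(C)C
A1 | alternative 1 | 2-ethenyl-1,3,3,5-tetramethylbicyclo[2.2.2]oct-5-en-2-ol (vinyl syn to the C5=C6 bridge; enantiomer as in the SMILES) | C=C[C@]1(O)C(C)(C)[C@H]2CC[C@]1(C)C=C2C
A2 | alternative 1 | (4aR,8aS)-1,1,4a,6-tetramethyl-3,4,4a,7,8,8a-hexahydronaphthalen-2(1H)-one | CC1=C[C@@]2(C)CCC(=O)C(C)(C)[C@H]2CC1
A3 | alternative 2 | ethyl (2E)-3-[(1R,2R)-1,3,3-trimethyl-2-(3-oxobutyl)cyclohexyl]prop-2-enoate | CCOC(=O)/C=C/[C@@]1(C)CCCC(C)(C)[C@H]1CCC(C)=O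
A4 | alternative 2 | ethyl 2-[(1R,2R,4aR,8aS)-2-hydroxy-2,5,5,8a-tetramethyldecahydronaphthalen-1-yl]acetate | CCOC(=O)C[C@@H]1[C@@]2(C)CCCC(C)(C)[C@H]2CC[C@@]1(C)O
A5 | alternative 3 | tert-butyl 2-(3,3-dimethyl-6-oxocyclohex-1-en-1-yl)acetate | CC(C)(C)OC(=O)CC1=CC(C)(C)CCC1=O
A6 | alternative 3 | [2-(2-methyl-1,3-dioxolan-2-yl)ethyl]magnesium bromide | CC1(CC[Mg]Br)OCCO1
A7 | alternative 3 | tert-butyl 2-{(1R,2R)-1,3,3-trimethyl-2-[2-(2-methyl-1,3-dioxolan-2-yl)ethyl]-6-oxocyclohexyl}acetate | CC(C)(C)OC(=O)C[C@@]1(C)C(=O)CCC(C)(C)[C@H]1CCC1(C)OCCO1
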